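**Retrosynthetic overview**
1. Target 34 ⇒ diol 26 + acid 32, joined last by selective acylation of the primary C15–OH.
2. Ten-membered carbocycle (formed second): C6–C7 bond by intramolecular Cr(II) allylation (Nozaki–Hiyama macrocyclisation) of bromomethyl-butenolide enal 23; this also sets C6 and C7 and unveils the α-methylene lactone.
3. Butenolide ring (formed first): C7 aldehyde 18 → vinylalumination (Baylis–Hillman-type adduct) → lactonisation onto C8–OH → SN2′ bromination.
4. Acyclic chain 16 ⇒ B-alkyl Suzuki coupling (C1–C2) of vinyl iodide 6 (from (R)-glycidol; acetylide opening, carboalumination) with diene 14 (syn-vinylcupration of an ynoate fixes C4=C5).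
5. Acid 32 ⇒ acetaldehyde + tert-butyl acrylate (Baylis–Hillman, acetate 1,3-transposition).

Assumption: germacrane locants are used (C12 lactone C=O on O–C8, C6 carbinol, C15 = CH2O on C4); 19–22 are carried as C7-epimer mixtures because C7 becomes sp2 in step 16.

**Step 1**
Reactants: 1 (R)-glycidol
Product: 2 (2S)-2-{[(4-methoxybenzyl)oxy]methyl}oxirane
Conditions: NaH, PMBCl, Bu4NI (cat.), THF/DMF, 0 °C → rt
Reagents that add atoms: 4-methoxybenzyl chloride, COc1ccc(CCl)cc1
Why: Williamson etherification of the primary alkoxide leaves the stereocentre untouched (R→S is only a CIP priority switch).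

**Step 2**
Reactants: 2 PMB glycidyl ether
Product: 3 (2S)-1-[(4-methoxybenzyl)oxy]pent-4-yn-2-ol
Conditions: HC≡CLi·ethylenediamine, DMSO, rt
Reagents that add atoms: lithium acetylide (ethylenediamine complex), [Li]C#C
Why: SN2 epoxide opening by acetylide at the terminal CH2 keeps the carbinol centre (future C8, S).

**Step 3**
Reactants: 3 homopropargylic alcohol
Product: 5 (2S,4E)-5-iodo-1-[(4-methoxybenzyl)oxy]-4-methylpent-4-en-2-ol, via alkenyl(dimethyl)alane 4 (not isolated)
Conditions: AlMe3 (3 equiv), Cp2ZrCl2 (0.25 equiv), CH2Cl2, 0 °C → rt; then I2, THF, −30 → 0 °C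
Reagents that add atoms: trimethylaluminium, C[Al](C)C; iodine, II
Why: Negishi Zr-catalysed syn-carboalumination puts Me on the internal carbon and Al on the terminus, and iodinolysis with retention gives the E vinyl iodide (C1=C10 geometry).

**Step 4**
Reactants: 5 iodo alcohol
Product: 6 triethyl({(2S,4E)-5-iodo-1-[(4-methoxybenzyl)oxy]-4-methylpent-4-en-2-yl}oxy)silane
Conditions: TESCl, imidazole, CH2Cl2, 0 °C
Reagents that add atoms: chlorotriethylsilane, CC[Si](Cl)(CC)CC
Why: Standard silylation of the secondary alcohol; no stereocentre is affected.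

**Step 5**
Reactants: 7 prop-2-yn-1-ol
Product: 8 tert-butyl(diphenyl)(prop-2-yn-1-yloxy)silane
Conditions: TBDPSCl, imidazole, CH2Cl2, rt
Reagents that add atoms: tert-butyl(chloro)diphenylsilane, CC(C)(C)[Si](Cl)(c1ccccc1)c1ccccc1
Why: Silylation installs the robust C15–O protecting group that survives to step 18.

**Step 6**
Reactants: 8 TBDPS propargyl ether
Product: 10 methyl 4-[(tert-butyldiphenylsilyl)oxy]but-2-ynoate, via lithium acetylide 9 (not isolated)
Conditions: n-BuLi, THF, −78 °C; then ClCO2Me, −78 → 0 °C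
Reagents that add atoms: methyl chloroformate, COC(=O)Cl
Why: Acetylide C-acylation with a chloroformate gives the ynoate (the ester carbon becomes C6).

**Step 7**
Reactants: 10 ynoate
Product: 12 methyl (2Z)-3-{[(tert-butyldiphenylsilyl)oxy]methyl}penta-2,4-dienoate, via alkenylcopper 11 (not isolated)
Conditions: CH2=CHMgBr (2.2 equiv), CuI (1.1 equiv), THF, −78 °C; quench NH4Cl/MeOH at −78 °C
Reagents that add atoms: vinylmagnesium bromide, C=C[Mg]Br
Why: Stereospecific syn-carbocupration of the ynoate and cold protonation with retention place CO2Me cis to CH2OSi, which is the C4=C5 geometry of the target.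

**Step 8**
Reactants: 12 dienoate
Product: 13 (2Z)-3-{[(tert-butyldiphenylsilyl)oxy]methyl}penta-2,4-dien-1-ol
Conditions: DIBAL-H (2.5 equiv), CH2Cl2, −78 °C; Rochelle salt
Reagents that add atoms: none
Why: 1,2-Reduction of the conjugated ester to the allylic alcohol does not disturb the alkene geometry.

**Step 9**
Reactants: 13 dienol
Product: 14 tert-butyl({(2Z)-2-ethenyl-4-[(triethylsilyl)oxy]but-2-en-1-yl}oxy)diphenylsilane
Conditions: TESCl, imidazole, CH2Cl2, 0 °C
Reagents that add atoms: chlorotriethylsilane, CC[Si](Cl)(CC)CC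
Why: Silylation differentiates C6–O (TES, labile) from C15–O (TBDPS, robust).

**Step 10**
Reactants: 14 diene bis-silyl ether; 6 vinyl iodide
Product: 16 (2S,4E,8Z)-8-{[(tert-butyldiphenylsilyl)oxy]methyl}-1-[(4-methoxybenzyl)oxy]-4-methyl-2,10-bis[(triethylsilyl)oxy]deca-4,8-diene, via B-alkyl-9-BBN 15 (not isolated)
Conditions: 14 (1.3 equiv), 9-BBN, THF, 0 °C → rt; then 6, PdCl2(dppf) (5 mol%), AsPh3, Cs2CO3, DMF/THF/H2O, rt
Reagents that add atoms: none
Why: 9-BBN adds anti-Markovnikov to the only monosubstituted alkene, and the B-alkyl Suzuki–Miyaura coupling forms C1–C2 with retention of the vinyl iodide geometry.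

**Step 11**
Reactants: 16 coupled PMB ether
Product: 17 (2S,4E,8Z)-8-{[(tert-butyldiphenylsilyl)oxy]methyl}-4-methyl-2,10-bis[(triethylsilyl)oxy]deca-4,8-dien-1-ol
Conditions: DDQ, CH2Cl2/pH 7 buffer, 0 °C
Reagents that add atoms: none
Why: Oxidative PMB cleavage under buffered conditions spares the silyl ethers and isolated alkenes.

**Step 12**
Reactants: 17 primary alcohol
Product: 18 (2S,4E,8Z)-8-{[(tert-butyldiphenylsilyl)oxy]methyl}-4-methyl-2,10-bis[(triethylsilyl)oxy]deca-4,8-dienal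
Conditions: Dess–Martin periodinane, NaHCO3, CH2Cl2, 0 °C → rt
Reagents that add atoms: none
Why: Buffered Dess–Martin oxidation gives the α-silyloxy aldehyde without epimerising C8 (used crude).

**Step 13**
Reactants: 18 aldehyde
Product: 19 methyl (3RS,4S,6E,10Z)-10-{[(tert-butyldiphenylsilyl)oxy]methyl}-3-hydroxy-6-methyl-2-methylidene-4,12-bis[(triethylsilyl)oxy]dodeca-6,10-dienoate
Conditions: DIBAL-H, NMO, THF, 0 °C; methyl propiolate, 0 °C; then 18, 0 °C → rt
Reagents that add atoms: methyl propiolate, C#CC(=O)OC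
Why: Hydroalumination of the propiolate gives an α-(methoxycarbonyl)vinylalane that adds 1,2 to the aldehyde (vinylalumination, Baylis–Hillman-type adduct); the new C7 configuration is irrelevant.

**Step 14**
Reactants: 19 hydroxy acrylate
Product: 21 (4RS,5S)-5-[(2E,6Z)-6-{[(tert-butyldiphenylsilyl)oxy]methyl}-8-hydroxy-2-methylocta-2,6-dien-1-yl]-4-hydroxy-3-methylideneoxolan-2-one, via trihydroxy ester 20 (not isolated)
Conditions: PPTS, MeOH/CH2Cl2, 0 °C → rt; then TsOH·H2O (cat.), CH2Cl2, rt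
Reagents that add atoms: none
Why: Mild acid methanolysis removes both TES groups but not the TBDPS ether, and the freed C8–OH lactonises (5-exo acyl substitution) with retention at C8.

**Step 15**
Reactants: 21 diol lactone
Product: 22 (2Z,6E)-3-{[(tert-butyldiphenylsilyl)oxy]methyl}-8-[(2S,3RS)-3-hydroxy-4-methylidene-5-oxooxolan-2-yl]-7-methylocta-2,6-dienal
Conditions: TEMPO (cat.), PhI(OAc)2, CH2Cl2, rt
Reagents that add atoms: none
Why: TEMPO/BAIB oxidation is selective for the primary allylic alcohol over the secondary one and does not isomerise the Z enal.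

**Step 16**
Reactants: 22 hydroxy lactone enal
Product: 23 (2Z,6E)-8-[(2S)-4-(bromomethyl)-5-oxo-2,5-dihydrofuran-2-yl]-3-{[(tert-butyldiphenylsilyl)oxy]methyl}-7-methylocta-2,6-dienal
Conditions: NBS, Me2S, CH2Cl2, −20 → 0 °C
Reagents that add atoms: N-bromosuccinimide, O=C1CCC(=O)N1Br
Why: Corey–Kim-type activation of the Baylis–Hillman alcohol and SN2′ attack of bromide at the exocyclic CH2 give the conjugated bromomethyl butenolide, removing the C7 centre and leaving C8 untouched.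

**Step 17**
Reactants: 23 bromomethyl butenolide enal
Product: 25 (3aS,4R,5Z,9E,11aS)-6-{[(tert-butyldiphenylsilyl)oxy]methyl}-4-hydroxy-10-methyl-3-methylidene-3a,4,7,8,11,11a-hexahydrocyclodeca[b]furan-2(3H)-one, via allylchromium(III) species 24 (not isolated)
Conditions: CrCl2 (10 equiv), degassed THF, rt, syringe-pump addition of 23 (final 2 mM)
Reagents that add atoms: none
Why: Intramolecular Nozaki–Hiyama (Barbier-type) allylation through a chair Zimmerman–Traxler transition state: γ-attack of the ring-locked E-type allylchromium gives the C6/C7 anti relationship, and bond formation anti to the C8 side chain gives the trans-fused lactone, i.e. 6R,7S from 8S.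

**Step 18**
Reactants: 25 macrocyclic silyl ether
Product: 26 (3aS,4R,5Z,9E,11aS)-4-hydroxy-6-(hydroxymethyl)-10-methyl-3-methylidene-3a,4,7,8,11,11a-hexahydrocyclodeca[b]furan-2(3H)-one
Conditions: HF·pyridine, pyridine, THF, 0 °C → rt
Reagents that add atoms: none
Why: Buffered fluoride desilylation is non-basic and non-nucleophilic enough to leave the α-methylene lactone intact.

**Step 19**
Reactants: 27 acetaldehyde; 28 tert-butyl acrylate
Product: 29 tert-butyl 3-hydroxy-2-methylidenebutanoate (racemic)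
Conditions: DABCO (0.2 equiv), neat, rt, 5–7 d
Reagents that add atoms: none
Why: Morita–Baylis–Hillman reaction; the racemic carbinol centre is removed in step 21.

**Step 20**
Reactants: 29 Baylis–Hillman alcohol
Product: 30 tert-butyl 3-(acetyloxy)-2-methylidenebutanoate (racemic)
Conditions: Ac2O, pyridine, DMAP (cat.), CH2Cl2, 0 °C → rt
Reagents that add atoms: acetic anhydride, CC(=O)OC(C)=O
Why: Simple acetylation of the secondary allylic alcohol.

**Step 21**
Reactants: 30 Baylis–Hillman acetate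
Product: 31 tert-butyl (2E)-2-[(acetyloxy)methyl]but-2-enoate
Conditions: DABCO (0.3 equiv), THF, reflux
Reagents that add atoms: none
Why: Amine-mediated SN2′/SN2 1,3-transposition of the acetate under thermodynamic control gives the conjugated primary acetate as the E isomer (methyl trans to the ester); minor Z isomer is removed by chromatography.

**Step 22**
Reactants: 31 tert-butyl ester
Product: 32 (2E)-2-[(acetyloxy)methyl]but-2-enoic acid
Conditions: TFA/CH2Cl2 (1:4), 0 °C → rt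
Reagents that add atoms: none
Why: Acidolysis of the tert-butyl ester (loss of isobutene) leaves the acetate and the alkene geometry intact.

**Step 23**
Reactants: 32 side-chain acid; 26 diol
Product: 34 [(3aS,4R,5Z,9E,11aS)-4-hydroxy-10-methyl-3-methylidene-2-oxo-2,3,3a,4,7,8,11,11a-octahydrocyclodeca[b]furan-6-yl]methyl (2E)-2-[(acetyloxy)methyl]but-2-enoate, via mixed anhydride 33 (not isolated)
Conditions: 32 (1.1 equiv), 2,4,6-Cl3C6H2COCl, Et3N, THF, 0 °C; then 26, DMAP (0.3 equiv), toluene, −20 → 0 °C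
Reagents that add atoms: none
Why: Yamaguchi esterification acylates the primary allylic C15–OH much faster than the hindered secondary C6–OH; no stereocentre is touched.

**Compound list**
1 | (R)-glycidol | OC[C@@H]1CO1 | starting material
2 | (2S)-2-{[(4-methoxybenzyl)oxy]methyl}oxirane | COc1ccc(COC[C@@H]2CO2)cc1 | intermediate
3 | (2S)-1-[(4-methoxybenzyl)oxy]pent-4-yn-2-ol | COc1ccc(COC[C@@H](O)CC#C)cc1 | intermediate
4 | O-dimethylaluminium alkoxide of the (E)-alkenyl(dimethyl)alane from 3 | COc1ccc(COC[C@@H](O[Al](C)C)C/C(C)=C/[Al](C)C)cc1 | intermediate (not isolated)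
5 | (2S,4E)-5-iodo-1-[(4-methoxybenzyl)oxy]-4-methylpent-4-en-2-ol | COc1ccc(COC[C@@H](O)C/C(C)=C/I)cc1 | intermediate
6 | triethyl({(2S,4E)-5-iodo-1-[(4-methoxybenzyl)oxy]-4-methylpent-4-en-2-yl}oxy)silane | COc1ccc(COC[C@@H](O[Si](CC)(CC)CC)C/C(C)=C/I)cc1 | intermediate
7 | prop-2-yn-1-ol | C#CCO | starting material
8 | tert-butyl(diphenyl)(prop-2-yn-1-yloxy)silane | C#CCO[Si](c1ccccc1)(c1ccccc1)C(C)(C)C | intermediate
9 | lithium acetylide of 8 | [Li]C#CCO[Si](c1ccccc1)(c1ccccc1)C(C)(C)C | intermediate (not isolated)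
10 | methyl 4-[(tert-butyldiphenylsilyl)oxy]but-2-ynoate | COC(=O)C#CCO[Si](c1ccccc1)(c1ccccc1)C(C)(C)C | intermediate
11 | α-cuprio dienoate (Cu cis to vinyl) | COC(=O)/C([Cu])=C(/C=C)CO[Si](c1ccccc1)(c1ccccc1)C(C)(C)C | intermediate (not isolated)
12 | methyl (2Z)-3-{[(tert-butyldiphenylsilyl)oxy]methyl}penta-2,4-dienoate | COC(=O)/C=C(/C=C)CO[Si](c1ccccc1)(c1ccccc1)C(C)(C)C | intermediate
13 | (2Z)-3-{[(tert-butyldiphenylsilyl)oxy]methyl}penta-2,4-dien-1-ol | OC/C=C(/C=C)CO[Si](c1ccccc1)(c1ccccc1)C(C)(C)C | intermediate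
14 | tert-butyl({(2Z)-2-ethenyl-4-[(triethylsilyl)oxy]but-2-en-1-yl}oxy)diphenylsilane | CC[Si](CC)(CC)OC/C=C(/C=C)CO[Si](c1ccccc1)(c1ccccc1)C(C)(C)C | intermediate
15 | B-alkyl-9-BBN from 14 (boron on C2) | CC[Si](CC)(CC)OC/C=C(/CCB1C2CCCC1CCC2)CO[Si](c1ccccc1)(c1ccccc1)C(C)(C)C | intermediate (not isolated)
16 | (2S,4E,8Z)-8-{[(tert-butyldiphenylsilyl)oxy]methyl}-1-[(4-methoxybenzyl)oxy]-4-methyl-2,10-bis[(triethylsilyl)oxy]deca-4,8-diene | COc1ccc(COC[C@@H](O[Si](CC)(CC)CC)C/C(C)=C/CC/C(CO[Si](c2ccccc2)(c2ccccc2)C(C)(C)C)=C/CO[Si](CC)(CC)CC)cc1 | intermediate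
17 | (2S,4E,8Z)-8-{[(tert-butyldiphenylsilyl)oxy]methyl}-4-methyl-2,10-bis[(triethylsilyl)oxy]deca-4,8-dien-1-ol | OC[C@@H](O[Si](CC)(CC)CC)C/C(C)=C/CC/C(CO[Si](c1ccccc1)(c1ccccc1)C(C)(C)C)=C/CO[Si](CC)(CC)CC | intermediate
18 | (2S,4E,8Z)-8-{[(tert-butyldiphenylsilyl)oxy]methyl}-4-methyl-2,10-bis[(triethylsilyl)oxy]deca-4,8-dienal | O=C[C@@H](O[Si](CC)(CC)CC)C/C(C)=C/CC/C(CO[Si](c1ccccc1)(c1ccccc1)C(C)(C)C)=C/CO[Si](CC)(CC)CC | intermediate
19 | methyl (3RS,4S,6E,10Z)-10-{[(tert-butyldiphenylsilyl)oxy]methyl}-3-hydroxy-6-methyl-2-methylidene-4,12-bis[(triethylsilyl)oxy]dodeca-6,10-dienoate | C=C(C(=O)OC)C(O)[C@@H](O[Si](CC)(CC)CC)C/C(C)=C/CC/C(CO[Si](c1ccccc1)(c1ccccc1)C(C)(C)C)=C/CO[Si](CC)(CC)CC | intermediate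
20 | methyl (3RS,4S,6E,10Z)-10-{[(tert-butyldiphenylsilyl)oxy]methyl}-3,4,12-trihydroxy-6-methyl-2-methylidenedodeca-6,10-dienoate | C=C(C(=O)OC)C(O)[C@@H](O)C/C(C)=C/CC/C(CO[Si](c1ccccc1)(c1ccccc1)C(C)(C)C)=C/CO | intermediate (not isolated)
21 | (4RS,5S)-5-[(2E,6Z)-6-{[(tert-butyldiphenylsilyl)oxy]methyl}-8-hydroxy-2-methylocta-2,6-dien-1-yl]-4-hydroxy-3-methylideneoxolan-2-one | C=C1C(=O)O[C@@H](C/C(C)=C/CC/C(CO[Si](c2ccccc2)(c2ccccc2)C(C)(C)C)=C/CO)C1O | intermediate
22 | (2Z,6E)-3-{[(tert-butyldiphenylsilyl)oxy]methyl}-8-[(2S,3RS)-3-hydroxy-4-methylidene-5-oxooxolan-2-yl]-7-methylocta-2,6-dienal | C=C1C(=O)O[C@@H](C/C(C)=C/CC/C(CO[Si](c2ccccc2)(c2ccccc2)C(C)(C)C)=C/C=O)C1O | intermediate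
23 | (2Z,6E)-8-[(2S)-4-(bromomethyl)-5-oxo-2,5-dihydrofuran-2-yl]-3-{[(tert-butyldiphenylsilyl)oxy]methyl}-7-methylocta-2,6-dienal | BrCC1=C[C@H](C/C(C)=C/CC/C(CO[Si](c2ccccc2)(c2ccccc2)C(C)(C)C)=C/C=O)OC1=O | intermediate
24 | allylchromium(III) dichloride from 23 (Cr on C13) | Cl[Cr](Cl)CC1=C[C@H](C/C(C)=C/CC/C(CO[Si](c2ccccc2)(c2ccccc2)C(C)(C)C)=C/C=O)OC1=O | intermediate (not isolated)
25 | (3aS,4R,5Z,9E,11aS)-6-{[(tert-butyldiphenylsilyl)oxy]methyl}-4-hydroxy-10-methyl-3-methylidene-3a,4,7,8,11,11a-hexahydrocyclodeca[b]furan-2(3H)-one | C=C1C(=O)O[C@H]2C/C(C)=C/CC/C(CO[Si](c3ccccc3)(c3ccccc3)C(C)(C)C)=C/[C@@H](O)[C@H]12 | intermediate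
26 | (3aS,4R,5Z,9E,11aS)-4-hydroxy-6-(hydroxymethyl)-10-methyl-3-methylidene-3a,4,7,8,11,11a-hexahydrocyclodeca[b]furan-2(3H)-one | C=C1C(=O)O[C@H]2C/C(C)=C/CC/C(CO)=C/[C@@H](O)[C@H]12 | intermediate
27 | acetaldehyde | CC=O | starting material
28 | tert-butyl acrylate | C=CC(=O)OC(C)(C)C | starting material
29 | tert-butyl 3-hydroxy-2-methylidenebutanoate (racemic) | C=C(C(C)O)C(=O)OC(C)(C)C | intermediate
30 | tert-butyl 3-(acetyloxy)-2-methylidenebutanoate (racemic) | C=C(C(C)OC(C)=O)C(=O)OC(C)(C)C | intermediate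
31 | tert-butyl (2E)-2-[(acetyloxy)methyl]but-2-enoate | CC(C)(C)OC(=O)/C(=C/C)COC(C)=O | intermediate
32 | (2E)-2-[(acetyloxy)methyl]but-2-enoic acid | OC(=O)/C(=C/C)COC(C)=O | intermediate
33 | (2E)-2-[(acetyloxy)methyl]but-2-enoic 2,4,6-trichlorobenzoic anhydride | O=C(OC(=O)/C(=C/C)COC(C)=O)c1c(Cl)cc(Cl)cc1Cl | intermediate (not isolated)
34 | [(3aS,4R,5Z,9E,11aS)-4-hydroxy-10-methyl-3-methylidene-2-oxo-2,3,3a,4,7,8,11,11a-octahydrocyclodeca[b]furan-6-yl]methyl (2E)-2-[(acetyloxy)methyl]but-2-enoate | C=C1C(=O)O[C@H]2C/C(C)=C/CC/C(COC(=O)/C(=C/C)COC(C)=O)=C/[C@@H](O)[C@H]12 | target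

**Totals**
Total step count: 23.
Longest linear sequence: 15 steps (steps 5–18, then 23; from 7 to 34). The glycidol branch is 14 steps and the acid branch 5.

**Three steps most likely to fail**

Step 17 (Cr(II) macrocyclisation; the ten-membered ring is strained and the C6 configuration depends on the transition state). The fallback sets out from 23 and comes back at 25. If the closure gives mainly the C6 epimer, that 6-epi macrocycle F1 is oxidised with Dess–Martin periodinane (NaHCO3, CH2Cl2, 0 °C) to the C6 ketone F2. The enone is then reduced under reagent control (Me-CBS of the required handedness, catecholborane, toluene, −78 °C) to give 25. C6 is then set by ketone reduction and not in the allylation transition state; a wrong C7 configuration could not be repaired this way.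

Step 10 (hydroboration of a 1,3-diene and B-alkyl Suzuki coupling in one pot). The fallback sets out from 14 and comes back at 16. Hydroboration–oxidation (9-BBN, THF; then NaBO3·4H2O) gives the primary alcohol F3, which can be purified and checked for regiochemistry. Iodination (I2, PPh3, imidazole, CH2Cl2) gives the homoallylic iodide F4. Zinc insertion (Zn dust, LiCl, THF) and Pd-catalysed Negishi coupling with 6 (Pd(PPh3)4, THF, rt) then give 16.

Step 16 (formation and handling of the labile bromomethyl butenolide next to an enal). The fallback sets out from 22 and comes back at 25, bypassing 23. Acetylation (Ac2O, pyridine, DMAP cat., CH2Cl2, 0 °C) gives the allylic acetate F5. This is cyclised directly by umpolung allylation (Pd(PPh3)4 cat., InI, THF, high dilution): the π-allylpalladium is reduced to an allylindium that adds to the enal through C7, giving 25.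

**Further compounds**
F1 | step 17 | (3aS,4S,5Z,9E,11aS)-6-{[(tert-butyldiphenylsilyl)oxy]methyl}-4-hydroxy-10-methyl-3-methylidene-3a,4,7,8,11,11a-hexahydrocyclodeca[b]furan-2(3H)-one (6-epi-25) | C=C1C(=O)O[C@H]2C/C(C)=C/CC/C(CO[Si](c3ccccc3)(c3ccccc3)C(C)(C)C)=C/[C@H](O)[C@H]12
F2 | step 17 | (3aR,5Z,9E,11aS)-6-{[(tert-butyldiphenylsilyl)oxy]methyl}-10-methyl-3-methylidene-7,8,11,11a-tetrahydrocyclodeca[b]furan-2,4(3H,3aH)-dione (C6 ketone; C7 spatially unchanged) | C=C1C(=O)O[C@H]2C/C(C)=C/CC/C(CO[Si](c3ccccc3)(c3ccccc3)C(C)(C)C)=C/C(=O)[C@H]12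
F3 | step 10 | (3Z)-3-{[(tert-butyldiphenylsilyl)oxy]methyl}-5-[(triethylsilyl)oxy]pent-3-en-1-ol | CC[Si](CC)(CC)OC/C=C(/CCO)CO[Si](c1ccccc1)(c1ccccc1)C(C)(C)C
F4 | step 10 | tert-butyl({(2Z)-2-(2-iodoethyl)-4-[(triethylsilyl)oxy]but-2-en-1-yl}oxy)diphenylsilane | CC[Si](CC)(CC)OC/C=C(/CCI)CO[Si](c1ccccc1)(c1ccccc1)C(C)(C)C
F5 | step 16 | (2S,3RS)-2-[(2E,6Z)-6-{[(tert-butyldiphenylsilyl)oxy]methyl}-2-methyl-8-oxoocta-2,6-dien-1-yl]-4-methylidene-5-oxooxolan-3-yl acetate | C=C1C(=O)O[C@@H](C/C(C)=C/CC/C(CO[Si](c2ccccc2)(c2ccccc2)C(C)(C)C)=C/C=O)C1OC(C)=O
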